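All constants are assumed; the flask was simulated.

In a one-step world L meets E, both fall together, and a single second-order law gives what is left at any time. This scheme has three steps, so I keep a ledger of L, the limiting reagent, and I watch L first.

    L + E → L.E (k1 = 0.10 M⁻¹ s⁻¹, Ea1 = 39.0 kJ mol⁻¹)
    L + E → X (k2 = 0.0036 M⁻¹ s⁻¹, Ea2 = 65.0 kJ mol⁻¹)
    L.E → Q (k3 = 0.021 s⁻¹, Ea3 = 72.0 kJ mol⁻¹)
    (constants at 0 °C)

| setting | north-east | east | west |
|---|---|---|---|
| L | 0.12 M | 0.12 M | 0.12 M |
| E | 1.20 equiv | 1.20 equiv | 1.20 equiv |
| temperature | 0 °C | 20 °C | 40 °C |
| time | 15 s | 15 s | 15 s |

- all constants are for 0 °C and move with temperature by the activation energies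

1. which of these there is most of at the end, counted by the L in it, north-east (Q / L / L.E / X)
2. which of these there is most of at the end, counted by the L in it, east (Q / L / L.E / X)
3. which of these there is most of at the end, counted by the L in it, west (Q / L / L.E / X)
4. final amount of the leader among these, as a percentage of the L charged, in north-east
5. final amount of the leader among these, as a percentage of the L charged, in east
6. final amount of the leader among these, as a percentage of the L charged, in west

1. The step from L.E to Q neither uses nor returns L or E. Both capture steps go with the same product of L and E, so together they act as the one-step world with their constants summed.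

2. At east the summed constant is 0.348 M⁻¹ s⁻¹, so 0.627 is its capture number, the summed constant times the charged L times the time. North-east has 0.186. West, with 0.897 M⁻¹ s⁻¹ and 0.139 M⁻¹ s⁻¹, has 1.86.

3. First entry, L left. With r the equivalents of E and N the capture number, the fraction left is (r − 1) / (r·exp((r − 1)N) − 1). This gives 81.4% for north-east, 55.5% for east and 26.9% for west.

4. In north-east L keeps more than the 18.6% captured, and in east more than the 44.5% captured. So L leads both, however the captured part divides.

5. West needs the other entries. In west X takes a constant share of capture, which gives 9.83%.

6. Now the two ends. In north-east L.E has a half-life of 33 s, longer than the 15 s of the run, so captured L waits there. In west, with step constant 1.20 s⁻¹, the half-life is 0.575 s, shorter than the run. So I put L.E in west near its quasi-steady level, where making equals using up, at about 1.13% at the end.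

7. In west the books close on Q at 62.1%, more than the L left, so I expect Q to lead west.

The forecast gives L at 81.4% for north-east, L at 55.5% for east and Q at 62% for west, saying of west that “L.E turns over within about a second”.

The simulation gives L at 81.4% for north-east, L at 55.5% for east and Q at 62.0% for west, where L stands at 26.9%, X at 9.83% and L.E at 1.23%.

The neighbouring flask is east read at 25 s instead. Its constants are unchanged, so the capture number grows with the time to 1.04. The same formula then leaves 41.8% of L, less than the 58.2% captured, so in this neighbour L may be overtaken, and I have to watch Q. The simulated neighbour has L at 41.8% and L.E at 7.27%, and its leader is Q at 46.7%.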